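**Retrosynthetic overview**

1. Target 33 ⇐ bicyclic alcohol 29 (C3 angeloylation, removal of three silyl ethers); 29 already holds the whole ent-labdane skeleton.
2. Key disconnection at C4–C5 and C9–C10 of the trans-decalin: 29 ⇐ acyclic (3R,4R)-epoxy-triene 28. One Lewis-acid cascade closes ring A (C4–C5), then ring B (C9–C10), relays C4, C5, C10 and C9 from the oxirane, and ends as the C8=C17 methylene by loss of silicon from C17.
3. The feature used is the quaternary C4 (CH3/CH2OH) next to the equatorial C3–O: the E-CH2OSi arm of a Sharpless-derived oxirane becomes the equatorial C18 hydroxymethyl through anti opening at C4.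
4. 28 ⇐ three pieces joined by two sp3–sp2 Negishi couplings (C12–C13 with iodobutenediol 12; C5–C6 with epoxy iodide 8) on the (Z)-allylsilane linchpin 19, which comes from 2,3-dihydrofuran by Ni-catalysed C–O coupling with Me3SiCH2MgCl.

Key step: step 15

Remark: the SMILES is read as the ent-labdane (3R,4S,5S,9R,10S; 13Z) with the 3-O-angelate and the C4 hydroxymethyl (C18) both equatorial on a trans-decalin; labdane numbering is used for the carbons of all intermediates.

**Route**

Step 1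
Reactants: 1 6-methylhept-5-en-2-one
Product: 3 6-methylhept-5-en-1-yne, via enol diethyl phosphate 2 (not isolated)
Conditions: LDA, THF, −78 °C; ClP(O)(OEt)2, −78 °C → rt; LDA (2.3 equiv), −78 °C → rt
Reagents that add atoms: none
Why: Kinetic deprotonation at the methyl group, O-phosphorylation and base-induced elimination of the enol phosphate should turn the methyl ketone into the terminal alkyne (enol phosphate elimination); no stereocentre is formed.

Step 2
Reactants: 3 6-methylhept-5-en-1-yne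
Product: 5 (1E)-1-iodo-2,6-dimethylhepta-1,5-diene, via alkenyldimethylalane 4 (not isolated)
Conditions: Me3Al, Cp2ZrCl2 (cat.), CH2Cl2, rt; then I2, THF, −30 °C
Reagents that add atoms: trimethylaluminium (C[Al](C)C); iodine (II)
Why: Zirconium-catalysed syn-carboalumination (Negishi carboalumination) places CH3 (C20) on the internal and Al on the terminal alkyne carbon, and iodinolysis with retention should give the (E)-iodide that fixes the C5=C10 geometry.

Step 3
Reactants: 5 (1E)-1-iodo-2,6-dimethylhepta-1,5-diene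
Product: 6 (2E,6E)-7-iodo-2,6-dimethylhepta-2,6-dien-1-ol
Conditions: SeO2 (cat.), t-BuOOH, salicylic acid (cat.), CH2Cl2, rt
Reagents that add atoms: tert-butyl hydroperoxide (CC(C)(C)OO)
Why: SeO2-catalysed allylic hydroxylation (ene reaction then [2,3]-shift) should attack the electron-rich prenyl terminus at its (E)-methyl group rather than the iodine-deactivated olefin, giving the (E)-allylic alcohol whose CH2O becomes C18.

Step 4
Reactants: 6 (2E,6E)-7-iodo-2,6-dimethylhepta-2,6-dien-1-ol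
Product: 7 {(2R,3R)-3-[(3E)-4-iodo-3-methylbut-3-en-1-yl]-2-methyloxiran-2-yl}methanol
Conditions: Ti(OiPr)4 (cat.), D-(−)-diethyl tartrate (cat.), t-BuOOH, 4 Å MS, CH2Cl2, −20 °C
Reagents that add atoms: tert-butyl hydroperoxide (CC(C)(C)OO)
Why: Sharpless asymmetric epoxidation with the D-(−)-tartrate should epoxidise the titanium-bound allylic alcohol on the face that gives the (2R,3R)-epoxy alcohol, which sets C3 (R) and the C4 centre that the key step later inverts.

Step 5
Reactants: 7 {(2R,3R)-3-[(3E)-4-iodo-3-methylbut-3-en-1-yl]-2-methyloxiran-2-yl}methanol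
Product: 8 tert-butyl({(2R,3R)-3-[(3E)-4-iodo-3-methylbut-3-en-1-yl]-2-methyloxiran-2-yl}methoxy)diphenylsilane
Conditions: TBDPSCl, imidazole, DMF, rt
Reagents that add atoms: tert-butyl(chloro)diphenylsilane (CC(C)(C)[Si](Cl)(c1ccccc1)c1ccccc1)
Why: Standard O-silylation of the primary alcohol; the bulky, weakly basic TBDPS ether should not take part in the later Lewis-acid opening of the oxirane.

Step 6
Reactants: 9 but-2-yne-1,4-diol
Product: 10 1,4-bis(tert-butyldiphenylsilyloxy)but-2-yne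
Conditions: TBDPSCl (2.2 equiv), imidazole, DMF, rt
Reagents that add atoms: tert-butyl(chloro)diphenylsilane (CC(C)(C)[Si](Cl)(c1ccccc1)c1ccccc1)
Why: Standard double O-silylation, which installs the protecting groups that C15–OH and C16–OH keep until the last step.

Step 7
Reactants: 10 1,4-bis(tert-butyldiphenylsilyloxy)but-2-yne
Product: 12 (2E)-1,4-bis(tert-butyldiphenylsilyloxy)-2-iodobut-2-ene, via alkenylstannane 11 (not isolated)
Conditions: Bu3SnH, PdCl2(PPh3)2 (cat.), THF, 0 °C → rt; then I2, CH2Cl2, 0 °C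
Reagents that add atoms: iodine (II)
Why: Pd-catalysed hydrostannation adds H and Sn syn across the symmetrical alkyne and iododestannylation proceeds with retention, so the iodide should have the two silyloxymethyl groups cis (the future 13Z geometry).

Step 8
Reactants: 13 2,3-dihydrofuran; 14 ethylene oxide
Product: 17 tert-butyl[2-(4,5-dihydrofuran-2-yl)ethoxy]dimethylsilane, via 5-lithio-2,3-dihydrofuran 15 (not isolated), via lithium alkoxide 16 (not isolated)
Conditions: t-BuLi, THF, −78 → 0 °C; ethylene oxide, −78 °C → rt; then TBSCl, DMF, rt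
Reagents that add atoms: tert-butyl(chloro)dimethylsilane (CC(C)(C)[Si](C)(C)Cl)
Why: α-Lithiation of the enol ether, opening of ethylene oxide and O-silylation of the alkoxide in one pot should give the 5-substituted dihydrofuran, in which the ring oxygen is locked cis to the ring CH2 that becomes C11.

Step 9
Reactants: 17 tert-butyl[2-(4,5-dihydrofuran-2-yl)ethoxy]dimethylsilane; 18 (trimethylsilyl)methylmagnesium chloride
Product: 19 (3Z)-6-(tert-butyldimethylsilyloxy)-4-(trimethylsilylmethyl)hex-3-en-1-ol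
Conditions: NiCl2(PPh3)2 (5 mol %), PhMe, 80 °C
Reagents that add atoms: none
Why: Nickel-catalysed Kumada-type cross-coupling of the enol ether C(sp2)–O bond proceeds with retention, so CH2SiMe3 (C17) should take the place of the ring oxygen cis to C11 and give the trisubstituted allylsilane as the (Z)-isomer.

Step 10
Reactants: 19 (3Z)-6-(tert-butyldimethylsilyloxy)-4-(trimethylsilylmethyl)hex-3-en-1-ol
Product: 21 tert-butyl{[(3Z)-6-iodo-3-(trimethylsilylmethyl)hex-3-en-1-yl]oxy}dimethylsilane, via primary mesylate 20 (not isolated)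
Conditions: MsCl, Et3N, CH2Cl2, 0 °C; then NaI, acetone, 50 °C
Reagents that add atoms: sodium iodide ([Na+].[I-])
Why: Mesylation and Finkelstein displacement (SN2) should give the primary iodide without exposing the allylsilane to electrophilic iodine.

Step 11
Reactants: 21 tert-butyl{[(3Z)-6-iodo-3-(trimethylsilylmethyl)hex-3-en-1-yl]oxy}dimethylsilane; 12 (2E)-1,4-bis(tert-butyldiphenylsilyloxy)-2-iodobut-2-ene
Product: 23 (2Z)-2-[(3Z)-6-(tert-butyldimethylsilyloxy)-4-(trimethylsilylmethyl)hex-3-en-1-yl]but-2-ene-1,4-diol bis(tert-butyldiphenylsilyl) ether, via alkylzinc iodide 22 (not isolated)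
Conditions: Zn dust, LiCl, THF, 40 °C; then 12, Pd(OAc)2 (cat.), SPhos (cat.), THF, rt
Reagents that add atoms: none
Why: Negishi coupling: zinc inserts into the primary C–I bond and palladium couples the alkylzinc with the alkenyl iodide with retention, which should form C12–C13 and carry the 13Z geometry over from 12.

Step 12
Reactants: 23 (2Z)-2-[(3Z)-6-(tert-butyldimethylsilyloxy)-4-(trimethylsilylmethyl)hex-3-en-1-yl]but-2-ene-1,4-diol bis(tert-butyldiphenylsilyl) ether
Product: 24 (2Z)-2-[(3Z)-6-hydroxy-4-(trimethylsilylmethyl)hex-3-en-1-yl]but-2-ene-1,4-diol bis(tert-butyldiphenylsilyl) ether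
Conditions: HF·pyridine, pyridine, THF, 0 °C
Reagents that add atoms: none
Why: Selective desilylation: buffered HF·pyridine should cleave the primary alkyl TBS ether much faster than the two TBDPS ethers and leave the C–SiMe3 bond of the allylsilane untouched.

Step 13
Reactants: 24 (2Z)-2-[(3Z)-6-hydroxy-4-(trimethylsilylmethyl)hex-3-en-1-yl]but-2-ene-1,4-diol bis(tert-butyldiphenylsilyl) ether
Product: 26 (2Z)-2-[(3Z)-6-iodo-4-(trimethylsilylmethyl)hex-3-en-1-yl]but-2-ene-1,4-diol bis(tert-butyldiphenylsilyl) ether, via primary mesylate 25 (not isolated)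
Conditions: MsCl, Et3N, CH2Cl2, 0 °C; then NaI, acetone, 50 °C
Reagents that add atoms: sodium iodide ([Na+].[I-])
Why: Mesylation and Finkelstein displacement (SN2) as in step 10 should convert the C6 alcohol into the iodide needed for the second fragment union.

Step 14
Reactants: 26 (2Z)-2-[(3Z)-6-iodo-4-(trimethylsilylmethyl)hex-3-en-1-yl]but-2-ene-1,4-diol bis(tert-butyldiphenylsilyl) ether; 8 tert-butyl({(2R,3R)-3-[(3E)-4-iodo-3-methylbut-3-en-1-yl]-2-methyloxiran-2-yl}methoxy)diphenylsilane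
Product: 28 (2Z)-2-{(3Z,7E)-10-[(2R,3R)-3-(tert-butyldiphenylsilyloxymethyl)-3-methyloxiran-2-yl]-8-methyl-4-(trimethylsilylmethyl)deca-3,7-dien-1-yl}but-2-ene-1,4-diol bis(tert-butyldiphenylsilyl) ether, via alkylzinc iodide 27 (not isolated)
Conditions: Zn dust, LiCl, THF, 40 °C; then 8, Pd(OAc)2 (cat.), SPhos (cat.), THF, rt
Reagents that add atoms: none
Why: Negishi coupling of the alkylzinc with the (E)-alkenyl iodide should form C5–C6 with retention of the C5=C10 geometry under neutral conditions that the trisubstituted oxirane tolerates.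

Step 15
Reactants: 28 (2Z)-2-{(3Z,7E)-10-[(2R,3R)-3-(tert-butyldiphenylsilyloxymethyl)-3-methyloxiran-2-yl]-8-methyl-4-(trimethylsilylmethyl)deca-3,7-dien-1-yl}but-2-ene-1,4-diol bis(tert-butyldiphenylsilyl) ether
Product: 29 (3R,4S,5S,9R,10S)-15,16,18-tris(tert-butyldiphenylsilyloxy)-ent-labda-8(17),13Z-dien-3-ol
Conditions: MeAlCl2 (3 equiv), CH2Cl2, −78 °C; then Et3N/MeOH, aq. Rochelle salt
Reagents that add atoms: none
Why: MeAlCl2 binds the oxirane oxygen, the C5=C10 π bond attacks C4 anti to the breaking C4–O bond, the C10 cation is taken up by C9 of the (Z)-allylsilane, and the β-silyl cation at C8 loses Me3Si to leave only the 8(17)-methylene. The closest known reaction type is the Lewis acid-promoted epoxy-polyene cyclization terminated by an allylsilane. Ring A closes in a 6-endo mode at the tertiary oxirane carbon and ring B in a 6-endo-trig mode, both through a chair–chair array that gives the trans-decalin. C3 (R) comes unchanged from the Sharpless oxirane; C4 is set by the stereospecific inversion, which puts the E-substituent of the oxirane (CH2OSi, C18) equatorial and the methyl axial; C5 and C10 follow from anti addition across the E C5=C10 bond (H-5 trans to CH3-20); C9 follows from the geometry of the C8=C9 bond (C11 equatorial). The step needs ionisation at C4 rather than C3 and no interference from the side-chain olefin: the tertiary oxirane carbon with a well-placed trisubstituted π nucleophile should secure the first, and the C13=C14 bond, flanked by two inductively withdrawing silyloxymethyl groups and left without a cation once silicon is lost, should secure the second.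

Step 16
Reactants: 29 (3R,4S,5S,9R,10S)-15,16,18-tris(tert-butyldiphenylsilyloxy)-ent-labda-8(17),13Z-dien-3-ol; 30 angelic acid
Product: 32 (3R,4S,5S,9R,10S)-15,16,18-tris(tert-butyldiphenylsilyloxy)-ent-labda-8(17),13Z-dien-3-yl (2Z)-2-methylbut-2-enoate, via angelic 2,4,6-trichlorobenzoic anhydride 31 (not isolated)
Conditions: 2,4,6-Cl3C6H2COCl, Et3N, PhMe, rt; then 29, PhMe, 80 °C
Reagents that add atoms: none
Why: Yamaguchi-type esterification through the mixed anhydride should acylate the hindered equatorial C3 hydroxyl at the less hindered angeloyl carbonyl without a nucleophilic catalyst, which keeps the (Z)-geometry of the angelate.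

Step 17
Reactants: 32 (3R,4S,5S,9R,10S)-15,16,18-tris(tert-butyldiphenylsilyloxy)-ent-labda-8(17),13Z-dien-3-yl (2Z)-2-methylbut-2-enoate
Product: 33 (3R,4S,5S,9R,10S)-15,16,18-trihydroxy-ent-labda-8(17),13Z-dien-3-yl (2Z)-2-methylbut-2-enoate (CNP0237954.1)
Conditions: HF·pyridine, pyridine, THF, 0 °C → rt
Reagents that add atoms: none
Why: Fluoride-mediated desilylation with buffered HF·pyridine should remove the three primary TBDPS ethers under mildly acidic conditions in which the angelate neither migrates to O18 nor isomerises.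

**Compound list**

1 | 6-methylhept-5-en-2-one | CC(C)=CCCC(C)=O | starting material
2 | 6-methylhepta-1,5-dien-2-yl diethyl phosphate | CC(C)=CCCC(=C)OP(=O)(OCC)OCC | intermediate
3 | 6-methylhept-5-en-1-yne | CC(C)=CCCC#C | intermediate
4 | [(1E)-2,6-dimethylhepta-1,5-dien-1-yl]dimethylalane | CC(C)=CCC/C(C)=C/[Al](C)C | intermediate
5 | (1E)-1-iodo-2,6-dimethylhepta-1,5-diene | CC(C)=CCC/C(C)=C/I | intermediate
6 | (2E,6E)-7-iodo-2,6-dimethylhepta-2,6-dien-1-ol | OC/C(C)=C/CC/C(C)=C/I | intermediate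
7 | {(2R,3R)-3-[(3E)-4-iodo-3-methylbut-3-en-1-yl]-2-methyloxiran-2-yl}methanol | OC[C@@]1(C)O[C@@H]1CC/C(C)=C/I | intermediate
8 | tert-butyl({(2R,3R)-3-[(3E)-4-iodo-3-methylbut-3-en-1-yl]-2-methyloxiran-2-yl}methoxy)diphenylsilane | CC(C)(C)[Si](c1ccccc1)(c1ccccc1)OC[C@@]1(C)O[C@@H]1CC/C(C)=C/I | intermediate
9 | but-2-yne-1,4-diol | OCC#CCO | starting material
10 | 1,4-bis(tert-butyldiphenylsilyloxy)but-2-yne | CC(C)(C)[Si](c1ccccc1)(c1ccccc1)OCC#CCO[Si](c1ccccc1)(c1ccccc1)C(C)(C)C | intermediate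
11 | (2E)-1,4-bis(tert-butyldiphenylsilyloxy)-2-(tributylstannyl)but-2-ene | CCCC[Sn](CCCC)(CCCC)/C(CO[Si](c1ccccc1)(c1ccccc1)C(C)(C)C)=C/CO[Si](c1ccccc1)(c1ccccc1)C(C)(C)C | intermediate
12 | (2E)-1,4-bis(tert-butyldiphenylsilyloxy)-2-iodobut-2-ene | I/C(CO[Si](c1ccccc1)(c1ccccc1)C(C)(C)C)=C/CO[Si](c1ccccc1)(c1ccccc1)C(C)(C)C | intermediate
13 | 2,3-dihydrofuran | C1CC=CO1 | starting material
14 | ethylene oxide | C1CO1 | starting material
15 | 5-lithio-2,3-dihydrofuran | [Li]C1=CCCO1 | intermediate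
16 | lithium 2-(4,5-dihydrofuran-2-yl)ethoxide | [Li+].[O-]CCC1=CCCO1 | intermediate
17 | tert-butyl[2-(4,5-dihydrofuran-2-yl)ethoxy]dimethylsilane | CC(C)(C)[Si](C)(C)OCCC1=CCCO1 | intermediate
18 | (trimethylsilyl)methylmagnesium chloride | C[Si](C)(C)C[Mg]Cl | starting material
19 | (3Z)-6-(tert-butyldimethylsilyloxy)-4-(trimethylsilylmethyl)hex-3-en-1-ol | CC(C)(C)[Si](C)(C)OCC/C(C[Si](C)(C)C)=C/CCO | intermediate
20 | (3Z)-6-(tert-butyldimethylsilyloxy)-4-(trimethylsilylmethyl)hex-3-en-1-yl methanesulfonate | CC(C)(C)[Si](C)(C)OCC/C(C[Si](C)(C)C)=C/CCOS(C)(=O)=O | intermediate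
21 | tert-butyl{[(3Z)-6-iodo-3-(trimethylsilylmethyl)hex-3-en-1-yl]oxy}dimethylsilane | CC(C)(C)[Si](C)(C)OCC/C(C[Si](C)(C)C)=C/CCI | intermediate
22 | alkylzinc iodide derived from 21 | CC(C)(C)[Si](C)(C)OCC/C(C[Si](C)(C)C)=C/CC[Zn]I | intermediate
23 | (2Z)-2-[(3Z)-6-(tert-butyldimethylsilyloxy)-4-(trimethylsilylmethyl)hex-3-en-1-yl]but-2-ene-1,4-diol bis(tert-butyldiphenylsilyl) ether | CC(C)(C)[Si](C)(C)OCC/C(C[Si](C)(C)C)=C/CC/C(CO[Si](c1ccccc1)(c1ccccc1)C(C)(C)C)=C/CO[Si](c1ccccc1)(c1ccccc1)C(C)(C)C | intermediate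
24 | (2Z)-2-[(3Z)-6-hydroxy-4-(trimethylsilylmethyl)hex-3-en-1-yl]but-2-ene-1,4-diol bis(tert-butyldiphenylsilyl) ether | OCC/C(C[Si](C)(C)C)=C/CC/C(CO[Si](c1ccccc1)(c1ccccc1)C(C)(C)C)=C/CO[Si](c1ccccc1)(c1ccccc1)C(C)(C)C | intermediate
25 | methanesulfonate of 24 | CS(=O)(=O)OCC/C(C[Si](C)(C)C)=C/CC/C(CO[Si](c1ccccc1)(c1ccccc1)C(C)(C)C)=C/CO[Si](c1ccccc1)(c1ccccc1)C(C)(C)C | intermediate
26 | (2Z)-2-[(3Z)-6-iodo-4-(trimethylsilylmethyl)hex-3-en-1-yl]but-2-ene-1,4-diol bis(tert-butyldiphenylsilyl) ether | ICC/C(C[Si](C)(C)C)=C/CC/C(CO[Si](c1ccccc1)(c1ccccc1)C(C)(C)C)=C/CO[Si](c1ccccc1)(c1ccccc1)C(C)(C)C | intermediate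
27 | alkylzinc iodide derived from 26 | I[Zn]CC/C(C[Si](C)(C)C)=C/CC/C(CO[Si](c1ccccc1)(c1ccccc1)C(C)(C)C)=C/CO[Si](c1ccccc1)(c1ccccc1)C(C)(C)C | intermediate
28 | (2Z)-2-{(3Z,7E)-10-[(2R,3R)-3-(tert-butyldiphenylsilyloxymethyl)-3-methyloxiran-2-yl]-8-methyl-4-(trimethylsilylmethyl)deca-3,7-dien-1-yl}but-2-ene-1,4-diol bis(tert-butyldiphenylsilyl) ether | CC(C)(C)[Si](c1ccccc1)(c1ccccc1)OC[C@@]1(C)O[C@@H]1CC/C(C)=C/CC/C(C[Si](C)(C)C)=C/CC/C(CO[Si](c1ccccc1)(c1ccccc1)C(C)(C)C)=C/CO[Si](c1ccccc1)(c1ccccc1)C(C)(C)C | intermediate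
29 | (3R,4S,5S,9R,10S)-15,16,18-tris(tert-butyldiphenylsilyloxy)-ent-labda-8(17),13Z-dien-3-ol | C=C1CC[C@H]2[C@@](C)(CC[C@@H](O)[C@]2(C)CO[Si](c3ccccc3)(c3ccccc3)C(C)(C)C)[C@@H]1CC/C(=C/CO[Si](c3ccccc3)(c3ccccc3)C(C)(C)C)CO[Si](c3ccccc3)(c3ccccc3)C(C)(C)C | intermediate
30 | angelic acid, (2Z)-2-methylbut-2-enoic acid | C/C=C(/C)C(=O)O | starting material
31 | angelic 2,4,6-trichlorobenzoic anhydride | C/C=C(/C)C(=O)OC(=O)c1c(Cl)cc(Cl)cc1Cl | intermediate
32 | (3R,4S,5S,9R,10S)-15,16,18-tris(tert-butyldiphenylsilyloxy)-ent-labda-8(17),13Z-dien-3-yl (2Z)-2-methylbut-2-enoate | C=C1CC[C@H]2[C@@](C)(CC[C@@H](OC(=O)/C(C)=C\C)[C@]2(C)CO[Si](c3ccccc3)(c3ccccc3)C(C)(C)C)[C@@H]1CC/C(=C/CO[Si](c3ccccc3)(c3ccccc3)C(C)(C)C)CO[Si](c3ccccc3)(c3ccccc3)C(C)(C)C | intermediate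
33 | (3R,4S,5S,9R,10S)-15,16,18-trihydroxy-ent-labda-8(17),13Z-dien-3-yl (2Z)-2-methylbut-2-enoate (CNP0237954.1) | C=C1CC[C@H]2[C@@](C)(CC[C@@H](OC(=O)/C(C)=C\C)[C@]2(C)CO)[C@@H]1CC/C(=C/CO)CO | target

**Step count and risk**

Total step count: 17. Longest linear sequence: 10 steps (steps 8–17, from 2,3-dihydrofuran); the branches are steps 1–5 (epoxy iodide 8) and steps 6–7 (iodide 12).

Steps most likely to fail:

Step 15 (key step). What may go wrong: the oxirane carbon C4 carries an inductively withdrawing silyloxymethyl group, so ionisation may be slow; a Lewis acid-induced 1,2-hydride shift, chloride opening or proton loss after closure of ring A could then compete with the second ring closure, and adventitious HCl could protodesilylate the allylsilane. Fallback (radical instead of cationic cascade): it sets out from dihydrofuran 17 and comes back to the route at alcohol 29. Nickel-catalysed ring opening of 17 with MeMgBr should give (3E)-6-(tert-butyldimethylsilyloxy)-4-methylhex-3-en-1-ol F1. Appel iodination (I2, PPh3, imidazole) should give tert-butyl{[(3E)-6-iodo-3-methylhex-3-en-1-yl]oxy}dimethylsilane F2, and zinc insertion its alkylzinc iodide F3. Negishi coupling of F3 with 12 should give (2Z)-2-[(3E)-6-(tert-butyldimethylsilyloxy)-4-methylhex-3-en-1-yl]but-2-ene-1,4-diol bis(tert-butyldiphenylsilyl) ether F4. HF·pyridine should give (2Z)-2-[(3E)-6-hydroxy-4-methylhex-3-en-1-yl]but-2-ene-1,4-diol bis(tert-butyldiphenylsilyl) ether F5, Appel iodination (2Z)-2-[(3E)-6-iodo-4-methylhex-3-en-1-yl]but-2-ene-1,4-diol bis(tert-butyldiphenylsilyl) ether F6, and zinc insertion its alkylzinc iodide F7. Negishi coupling of F7 with 8 should give the C8-methyl analogue of epoxide 28 F8. F8 is then treated with Cp2TiCl (from Cp2TiCl2 and Mn, THF, rt): homolytic opening of the oxirane to the tertiary C4 radical, 6-endo/6-endo radical cyclisation and titanium-mediated loss of a hydrogen from the C17 methyl should give 29 after aqueous work-up. In this variant C4 is no longer set by inversion; it rests on the chair preference that keeps the larger CH2OSi group equatorial, so a C4 epimer may have to be separated.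

Step 16. What may go wrong: acylation of the hindered C3 hydroxyl next to the quaternary C4 may be slow, and during prolonged heating the activated angeloyl unit may isomerise to the (E)-tigloyl isomer. Fallback (build the Z-olefin on the ester instead of transferring it): it sets out from 29 and comes back at 32. DCC/DMAP esterification of 29 with 2-[bis(2,2,2-trifluoroethoxy)phosphoryl]propanoic acid should give the 3-O-{2-[bis(2,2,2-trifluoroethoxy)phosphoryl]propanoyl} ester of 29 F9 (both epimers at the phosphonate α-carbon), and Still–Gennari olefination (KHMDS, 18-crown-6, THF, −78 °C, acetaldehyde) should then give the (Z)-2-methylbut-2-enoate 32.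

Step 9. What may go wrong: oxidative addition of nickel into the trisubstituted enol ether C–O bond may be sluggish, with loss of the silyl ether or erosion of the olefin geometry on prolonged heating with the Grignard reagent. Fallback (carbometalation of an alkyne instead of C–O coupling): it sets out from Grignard reagent 18 and comes back at 19. Syn-carbocupration of commercial 4-(tert-butyldimethylsilyloxy)but-1-yne F10 with (trimethylsilyl)methylcopper F11 (from 18 and CuBr·SMe2, Et2O/Me2S, −25 °C) should give the (1Z)-4-(tert-butyldimethylsilyloxy)-2-(trimethylsilylmethyl)but-1-en-1-ylcopper F12, and trapping of F12 with ethylene oxide 14 should give 19 with the same olefin geometry.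

Further compounds
F1 | step 15 | (3E)-6-(tert-butyldimethylsilyloxy)-4-methylhex-3-en-1-ol | CC(C)(C)[Si](C)(C)OCC/C(C)=C/CCO
F2 | step 15 | tert-butyl{[(3E)-6-iodo-3-methylhex-3-en-1-yl]oxy}dimethylsilane | CC(C)(C)[Si](C)(C)OCC/C(C)=C/CCI
F3 | step 15 | alkylzinc iodide derived from F2 | CC(C)(C)[Si](C)(C)OCC/C(C)=C/CC[Zn]I
F4 | step 15 | (2Z)-2-[(3E)-6-(tert-butyldimethylsilyloxy)-4-methylhex-3-en-1-yl]but-2-ene-1,4-diol bis(tert-butyldiphenylsilyl) ether | CC(C)(C)[Si](C)(C)OCC/C(C)=C/CC/C(CO[Si](c1ccccc1)(c1ccccc1)C(C)(C)C)=C/CO[Si](c1ccccc1)(c1ccccc1)C(C)(C)C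
F5 | step 15 | (2Z)-2-[(3E)-6-hydroxy-4-methylhex-3-en-1-yl]but-2-ene-1,4-diol bis(tert-butyldiphenylsilyl) ether | OCC/C(C)=C/CC/C(CO[Si](c1ccccc1)(c1ccccc1)C(C)(C)C)=C/CO[Si](c1ccccc1)(c1ccccc1)C(C)(C)C
F6 | step 15 | (2Z)-2-[(3E)-6-iodo-4-methylhex-3-en-1-yl]but-2-ene-1,4-diol bis(tert-butyldiphenylsilyl) ether | ICC/C(C)=C/CC/C(CO[Si](c1ccccc1)(c1ccccc1)C(C)(C)C)=C/CO[Si](c1ccccc1)(c1ccccc1)C(C)(C)C
F7 | step 15 | alkylzinc iodide derived from F6 | I[Zn]CC/C(C)=C/CC/C(CO[Si](c1ccccc1)(c1ccccc1)C(C)(C)C)=C/CO[Si](c1ccccc1)(c1ccccc1)C(C)(C)C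
F8 | step 15 | C8-methyl analogue of epoxide 28 (CH3 in place of CH2SiMe3) | CC(C)(C)[Si](c1ccccc1)(c1ccccc1)OC[C@@]1(C)O[C@@H]1CC/C(C)=C/CC/C(C)=C/CC/C(CO[Si](c1ccccc1)(c1ccccc1)C(C)(C)C)=C/CO[Si](c1ccccc1)(c1ccccc1)C(C)(C)C
F9 | step 16 | 3-O-{2-[bis(2,2,2-trifluoroethoxy)phosphoryl]propanoyl} ester of 29 | C=C1CC[C@H]2[C@@](C)(CC[C@@H](OC(=O)C(C)P(=O)(OCC(F)(F)F)OCC(F)(F)F)[C@]2(C)CO[Si](c3ccccc3)(c3ccccc3)C(C)(C)C)[C@@H]1CC/C(=C/CO[Si](c3ccccc3)(c3ccccc3)C(C)(C)C)CO[Si](c3ccccc3)(c3ccccc3)C(C)(C)C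
F10 | step 9 | 4-(tert-butyldimethylsilyloxy)but-1-yne | CC(C)(C)[Si](C)(C)OCCC#C
F11 | step 9 | (trimethylsilyl)methylcopper | C[Si](C)(C)C[Cu]
F12 | step 9 | (1Z)-4-(tert-butyldimethylsilyloxy)-2-(trimethylsilylmethyl)but-1-en-1-ylcopper | CC(C)(C)[Si](C)(C)OCC/C(C[Si](C)(C)C)=C/[Cu]
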